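**Retrosynthetic overview**

- The target is a benzophenone of ring A (2-ethyl-4,6-dihydroxyphenyl) and ring B (2,4-dihydroxyphenyl carrying at C6 a CH2 group to ring C, a 4-hydroxy-2-pyranone).
- Key disconnection: the bond between the ketone carbon and C1 of ring B, made as a Claisen bond between acyl imidazolide 8 (ring A) and a methyl carbanion of bis-pyranone 5. In the same operation ring B is folded from the masked polyketone.
- Enabling feature: ring B is a 2-acylresorcinol (OH on C2 and C4, carbon substituents on C1 and C6). C1 is therefore the central carbon of a β-diketone, and C1–C6 is an aldol bond of a 1,3,5,7-tetraketone, which can be stored as a 4-pyranone (temporary ring D). The acidic 4-OH of ring C protects that ring as its anion in base.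
- Order of rings: ring C is bought (1); ring D is closed in step 2; ring A is bought (6); ring B is formed last from ring D (step 5); the methyl ethers are then removed.

Key step: step 5

Remark: the target has no stereocentre and is handled as the 4-hydroxy-2-pyranone tautomer drawn; compounds 1, 3 and 6 are taken as commercial.

**Route**

Step 1
Reactants: 1 4-hydroxy-6-methyl-2H-pyran-2-one (triacetic acid lactone)
Product: 2 4-hydroxy-6-(2-oxopropyl)-2H-pyran-2-one
Conditions: LiN(iPr)2 (2.2 equiv), THF, −78 to −20 °C; MeC(O)N(OMe)Me (1.2 equiv), −78 to 0 °C; aq. HCl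
Reagents that add atoms: N-methoxy-N-methylacetamide, CC(=O)N(C)OC
Why: Two equivalents of base should give the O,C-dianion of 1, whose only carbanion (on the 6-methyl group) adds to the amide, and the chelated tetrahedral adduct keeps the new ketone masked until work-up (dianion C-acylation, Weinreb ketone synthesis).

Step 2
Reactants: 2 4-hydroxy-6-(2-oxopropyl)-2H-pyran-2-one; 3 methyl (2E)-3-methoxybut-2-enoate
Product: 5 4-hydroxy-6-[(6-methyl-4-oxo-4H-pyran-2-yl)methyl]-2H-pyran-2-one, via enol ether triketone 4 (not isolated)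
Conditions: LiN(iPr)2 (3.2 equiv), THF, −78 to −30 °C; 3 (1.2 equiv), −78 to 0 °C; then HCl (4 M in dioxane, excess), 0 to 25 °C
Reagents that add atoms: none
Why: The trianion of 2 should react at its last-formed terminal CH2 carbanion with the ester carbonyl of 3 (Claisen acylation; the β-carbon of 3 is fully substituted and deactivated by its methoxy group), and acid then closes ring D by attack of the enol oxygen on the methoxy-bearing carbon with loss of methanol (cyclisation of a 1,3,5-tricarbonyl mono-enol ether to a 4-pyranone).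

Step 3
Reactants: 6 2,4-dimethoxy-6-methylbenzoic acid
Product: 7 2-ethyl-4,6-dimethoxybenzoic acid
Conditions: LiN(iPr)2 (2.2 equiv), THF, −78 to 0 °C; MeI (1.1 equiv), −78 °C; aq. HCl
Reagents that add atoms: iodomethane, CI
Why: Carboxylate-assisted lateral (benzylic) lithiation of the o-toluic acid should give the dianion, which is methylated on carbon; a second alkylation is not expected because the base is used up and the new secondary benzylic hydrogens are less acidic.

Step 4
Reactants: 7 2-ethyl-4,6-dimethoxybenzoic acid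
Product: 8 1-(2-ethyl-4,6-dimethoxybenzoyl)-1H-imidazole
Conditions: 1,1'-carbonyldiimidazole (1.2 equiv), THF, 25 to 50 °C; rapid cold water wash, dry
Reagents that add atoms: 1,1'-carbonyldiimidazole, O=C(n1ccnc1)n1ccnc1
Why: Acyl imidazolide formation under neutral conditions should give a twisted, reactive acyl donor that acylates carbanions on carbon at −78 °C despite the two ortho substituents, and whose leaving group later serves as base.

Step 5
Reactants: 5 4-hydroxy-6-[(6-methyl-4-oxo-4H-pyran-2-yl)methyl]-2H-pyran-2-one; 8 1-(2-ethyl-4,6-dimethoxybenzoyl)-1H-imidazole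
Product: 11 (2-ethyl-4,6-dimethoxyphenyl){2,4-dihydroxy-6-[(4-hydroxy-2-oxo-2H-pyran-6-yl)methyl]phenyl}methanone, via aroylmethyl pyranone 9 (not isolated), via open-chain tetraketone 10 (not isolated)
Conditions: 5, LiN(iPr)2 (3.2 equiv), THF–DMPU, −78 to −20 °C; 8 (1.0 equiv), −78 to 0 °C; then aq. KOH (1 M), MeOH, 25 to 45 °C, Ar; aq. HCl to pH 2
Reagents that add atoms: none
Why: Three equivalents of LiN(iPr)2 should deprotonate 5 in the order ring C hydroxyl, inter-ring CH2, 6-methyl group of ring D, and the last-formed, least stabilised CH2 carbanion attacks acyl imidazolide 8 (Claisen C-acylation), joining the ketone carbon to the future C1 of ring B and leaving 9 as its enolate, with the released imidazolide taking up that proton. In aqueous KOH, hydroxide adds to the ring D carbon that carries the pyranylmethyl group, ring D opens to tetraketone 10, the C2 enolate of 10 adds to the C7 ketone just set free, and loss of water (the oxygen that hydroxide brought in) with enolisation gives the 2-aroylresorcinol ring B. The closest known reaction types are the terminal aroylation of polyanions of 1,3,5-tricarbonyl compounds and the alkali-induced conversion of 2-(acylmethyl)-4-pyranones into 2-acylresorcinols, here run in one flask. Ring B closes by a 6-(enolendo)-exo-trig aldol condensation between C2 and C7 of 10 (C1 and C6 of ring B); no stereocentre is formed. Three selectivities are needed: acylation at the methyl-derived carbon (secured by the reactivity order of polyanion sites); aldol closure C2 to C7 and not C6 to C1 or C8 to C3 (the C1 ketone is a twisted aryl ketone flanked by ethyl and methoxy, C3 is held as an enolate, and C8 beside the anionic ring C is barely acidic); and survival of ring C (as its pyranolate anion it should resist hydroxide under these mild conditions).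

Step 6
Reactants: 11 (2-ethyl-4,6-dimethoxyphenyl){2,4-dihydroxy-6-[(4-hydroxy-2-oxo-2H-pyran-6-yl)methyl]phenyl}methanone
Product: 12 (2-ethyl-4,6-dihydroxyphenyl){2,4-dihydroxy-6-[(4-hydroxy-2-oxo-2H-pyran-6-yl)methyl]phenyl}methanone
Conditions: BBr3 (8 equiv), CH2Cl2, −78 to 25 °C; MeOH, then H2O
Reagents that add atoms: none
Why: Lewis-acid cleavage of both aryl methyl ethers with BBr3 (the ortho one assisted by chelation to the ketone) should leave the diaryl ketone, the free phenols and the 4-hydroxy-2-pyranone untouched, and the only organic by-product is volatile bromomethane.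

**Compound list**

1 | 4-hydroxy-6-methyl-2H-pyran-2-one | Cc1cc(O)cc(=O)o1 | starting material
2 | 4-hydroxy-6-(2-oxopropyl)-2H-pyran-2-one | CC(=O)Cc1cc(O)cc(=O)o1 | intermediate
3 | methyl (2E)-3-methoxybut-2-enoate | CO/C(C)=C/C(=O)OC | starting material
4 | 4-hydroxy-6-[(5E)-6-methoxy-2,4-dioxohept-5-en-1-yl]-2H-pyran-2-one | CO/C(C)=C/C(=O)CC(=O)Cc1cc(O)cc(=O)o1 | intermediate
5 | 4-hydroxy-6-[(6-methyl-4-oxo-4H-pyran-2-yl)methyl]-2H-pyran-2-one | Cc1cc(=O)cc(Cc2cc(O)cc(=O)o2)o1 | intermediate
6 | 2,4-dimethoxy-6-methylbenzoic acid | Cc1cc(OC)cc(OC)c1C(=O)O | starting material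
7 | 2-ethyl-4,6-dimethoxybenzoic acid | CCc1cc(OC)cc(OC)c1C(=O)O | intermediate
8 | 1-(2-ethyl-4,6-dimethoxybenzoyl)-1H-imidazole | CCc1cc(OC)cc(OC)c1C(=O)n1ccnc1 | intermediate
9 | 6-({6-[2-(2-ethyl-4,6-dimethoxyphenyl)-2-oxoethyl]-4-oxo-4H-pyran-2-yl}methyl)-4-hydroxy-2H-pyran-2-one | CCc1cc(OC)cc(OC)c1C(=O)Cc1cc(=O)cc(Cc2cc(O)cc(=O)o2)o1 | intermediate
10 | 1-(2-ethyl-4,6-dimethoxyphenyl)-8-(4-hydroxy-2-oxo-2H-pyran-6-yl)octane-1,3,5,7-tetrone | CCc1cc(OC)cc(OC)c1C(=O)CC(=O)CC(=O)CC(=O)Cc1cc(O)cc(=O)o1 | intermediate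
11 | (2-ethyl-4,6-dimethoxyphenyl){2,4-dihydroxy-6-[(4-hydroxy-2-oxo-2H-pyran-6-yl)methyl]phenyl}methanone | CCc1cc(OC)cc(OC)c1C(=O)c1c(O)cc(O)cc1Cc1cc(O)cc(=O)o1 | intermediate
12 | (2-ethyl-4,6-dihydroxyphenyl){2,4-dihydroxy-6-[(4-hydroxy-2-oxo-2H-pyran-6-yl)methyl]phenyl}methanone | CCc1cc(O)cc(O)c1C(=O)c1c(O)cc(O)cc1Cc1cc(O)cc(=O)o1 | target

**Step count**

Total steps: 6. Longest linear sequence: 4 steps (1, 2, 5, 6; the branch 3, 4, 5, 6 is equally long).

**Three steps most likely to fail**

Step 5. What may go wrong: acylation at the inter-ring CH or on oxygen instead of the terminal carbanion; incomplete opening of the anionic ring D; hydrolytic opening and decarboxylation of ring C on prolonged exposure to alkali; retro-Claisen loss of the aroyl group. The fallback sets out from 7 and comes back at 12, forming the same bond by electrophilic aromatic substitution. Acid 7 and purchased methyl (3,5-dimethoxyphenyl)acetate are joined by Friedel–Crafts acylation through the mixed trifluoroacetic anhydride ((CF3CO)2O, CH2Cl2, 0 to 25 °C). This should acylate the position between the CH2 group and a methoxy group, para to the other methoxy group, and give methyl 2-[2-(2-ethyl-4,6-dimethoxybenzoyl)-3,5-dimethoxyphenyl]acetate F1. Saponification (LiOH, THF/H2O) should give 2-[2-(2-ethyl-4,6-dimethoxybenzoyl)-3,5-dimethoxyphenyl]acetic acid F2. 1,1'-Carbonyldiimidazole converts it into 1-{[2-(2-ethyl-4,6-dimethoxybenzoyl)-3,5-dimethoxyphenyl]acetyl}-1H-imidazole F3 (used in solution), which is added to an excess of the lithium dienolate of 2,2,6-trimethyl-4H-1,3-dioxin-4-one (LiN(SiMe3)2, THF, −78 °C) to give 6-{3-[2-(2-ethyl-4,6-dimethoxybenzoyl)-3,5-dimethoxyphenyl]-2-oxopropyl}-2,2-dimethyl-4H-1,3-dioxin-4-one F4. Heating in toluene (110 °C) expels acetone, and the acylketene should close to 6-[2-(2-ethyl-4,6-dimethoxybenzoyl)-3,5-dimethoxybenzyl]-4-hydroxy-2H-pyran-2-one F5. BBr3 in CH2Cl2 then cleaves all four methyl ethers to give 12.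

Step 2. What may go wrong: proton transfer from the γ-methyl group of 3 to the trianion; addition–elimination at the methoxy-bearing carbon of 3 instead of attack at the ester carbonyl; carbocyclisation of the inter-ring carbanion onto the enol ether on warming. The fallback sets out from 2 and comes back at 5, growing the chain by two-carbon units that offer neither a vinylogous acidic position nor a Michael acceptor. The trianion of 2 (LiN(iPr)2, 3.2 equiv, THF, −78 °C) is acetylated with N-methoxy-N-methylacetamide to give 4-hydroxy-6-(2,4-dioxopentyl)-2H-pyran-2-one F6. Its tetraanion (LiN(iPr)2, 4.2 equiv) is acetylated in the same way to give 4-hydroxy-6-(2,4,6-trioxoheptyl)-2H-pyran-2-one F7. Cold concentrated H2SO4 should then close the 1,3,5-triketone to ring D and give 5.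

Step 6. What may go wrong: incomplete cleavage of the methoxy group para to the ketone; precipitation of partly cleaved boron phenoxides; acid-induced condensation of the electron-rich rings during long exposure. The fallback sets out from 7 and comes back at 12, moving the ether cleavage to a simple early intermediate and ending with hydrogenolysis. Acid 7 is demethylated (BBr3, CH2Cl2) to 2-ethyl-4,6-dihydroxybenzoic acid F8. Benzylation (BnBr, K2CO3, DMF) gives benzyl 2,4-bis(benzyloxy)-6-ethylbenzoate F9, and saponification (KOH, aqueous dioxane, reflux) gives 2,4-bis(benzyloxy)-6-ethylbenzoic acid F10. 1,1'-Carbonyldiimidazole gives 1-[2,4-bis(benzyloxy)-6-ethylbenzoyl]-1H-imidazole F11. Under the conditions of step 5, F11 and 5 should give, by way of 6-[(6-{2-[2,4-bis(benzyloxy)-6-ethylphenyl]-2-oxoethyl}-4-oxo-4H-pyran-2-yl)methyl]-4-hydroxy-2H-pyran-2-one F12 and 1-[2,4-bis(benzyloxy)-6-ethylphenyl]-8-(4-hydroxy-2-oxo-2H-pyran-6-yl)octane-1,3,5,7-tetrone F13 (neither isolated), [2,4-bis(benzyloxy)-6-ethylphenyl]{2,4-dihydroxy-6-[(4-hydroxy-2-oxo-2H-pyran-6-yl)methyl]phenyl}methanone F14. Brief hydrogenolysis (H2, Pd/C, EtOAc, 25 °C) should then give 12.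

**Further compounds**

F1 | step 5 | methyl 2-[2-(2-ethyl-4,6-dimethoxybenzoyl)-3,5-dimethoxyphenyl]acetate | CCc1cc(OC)cc(OC)c1C(=O)c1c(OC)cc(OC)cc1CC(=O)OC
F2 | step 5 | 2-[2-(2-ethyl-4,6-dimethoxybenzoyl)-3,5-dimethoxyphenyl]acetic acid | CCc1cc(OC)cc(OC)c1C(=O)c1c(OC)cc(OC)cc1CC(=O)O
F3 | step 5 | 1-{[2-(2-ethyl-4,6-dimethoxybenzoyl)-3,5-dimethoxyphenyl]acetyl}-1H-imidazole | CCc1cc(OC)cc(OC)c1C(=O)c1c(OC)cc(OC)cc1CC(=O)n1ccnc1
F4 | step 5 | 6-{3-[2-(2-ethyl-4,6-dimethoxybenzoyl)-3,5-dimethoxyphenyl]-2-oxopropyl}-2,2-dimethyl-4H-1,3-dioxin-4-one | CCc1cc(OC)cc(OC)c1C(=O)c2c(OC)cc(OC)cc2CC(=O)CC3=CC(=O)OC(C)(C)O3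
F5 | step 5 | 6-[2-(2-ethyl-4,6-dimethoxybenzoyl)-3,5-dimethoxybenzyl]-4-hydroxy-2H-pyran-2-one | CCc1cc(OC)cc(OC)c1C(=O)c1c(OC)cc(OC)cc1Cc1cc(O)cc(=O)o1
F6 | step 2 | 4-hydroxy-6-(2,4-dioxopentyl)-2H-pyran-2-one | CC(=O)CC(=O)Cc1cc(O)cc(=O)o1
F7 | step 2 | 4-hydroxy-6-(2,4,6-trioxoheptyl)-2H-pyran-2-one | CC(=O)CC(=O)CC(=O)Cc1cc(O)cc(=O)o1
F8 | step 6 | 2-ethyl-4,6-dihydroxybenzoic acid | CCc1cc(O)cc(O)c1C(=O)O
F9 | step 6 | benzyl 2,4-bis(benzyloxy)-6-ethylbenzoate | CCc1cc(OCc2ccccc2)cc(OCc2ccccc2)c1C(=O)OCc1ccccc1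
F10 | step 6 | 2,4-bis(benzyloxy)-6-ethylbenzoic acid | CCc1cc(OCc2ccccc2)cc(OCc2ccccc2)c1C(=O)O
F11 | step 6 | 1-[2,4-bis(benzyloxy)-6-ethylbenzoyl]-1H-imidazole | CCc1cc(OCc2ccccc2)cc(OCc2ccccc2)c1C(=O)n1ccnc1
F12 | step 6 | 6-[(6-{2-[2,4-bis(benzyloxy)-6-ethylphenyl]-2-oxoethyl}-4-oxo-4H-pyran-2-yl)methyl]-4-hydroxy-2H-pyran-2-one | CCc1cc(OCc2ccccc2)cc(OCc2ccccc2)c1C(=O)Cc1cc(=O)cc(Cc2cc(O)cc(=O)o2)o1
F13 | step 6 | 1-[2,4-bis(benzyloxy)-6-ethylphenyl]-8-(4-hydroxy-2-oxo-2H-pyran-6-yl)octane-1,3,5,7-tetrone | CCc1cc(OCc2ccccc2)cc(OCc2ccccc2)c1C(=O)CC(=O)CC(=O)CC(=O)Cc1cc(O)cc(=O)o1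
F14 | step 6 | [2,4-bis(benzyloxy)-6-ethylphenyl]{2,4-dihydroxy-6-[(4-hydroxy-2-oxo-2H-pyran-6-yl)methyl]phenyl}methanone | CCc1cc(OCc2ccccc2)cc(OCc2ccccc2)c1C(=O)c1c(O)cc(O)cc1Cc1cc(O)cc(=O)o1
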